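Read 1.05 equiv of J as a surplus of 0.0500 and you have counted J that D may take from you.

| setting | ash | alder | flask |
|---|---|---|---|
| L | 0.050 M | 0.050 M | 0.050 M |
| J | 1.05 equiv | 1.05 equiv | 1.05 equiv |
| D | 1 mM | 1.5 mM | 1.00 mM |
| temperature | 60 °C | 60 °C | 60 °C |
| remark | the very flask that is asked about, followed so far | run made earlier |  |
| time |  |  | 6.0 min |

- ash (time / min: Q / %): 0.200: 17; 0.500: 26; 1.00: 32; 1.50: 35; 2.00: 33; 3.00: 38; 4.00: 37
- alder (time / min: Q / %): 0.833: 27; 1.50: 33; 2.50: 39; 3.00: 37; 4.00: 40; 5.00: 38; 6.00: 41

(each reading ± 1.5 percentage points)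

- zeta: at 6.0 min take out 90% of the Q then present, then wait 3.0 min
- eta: at 6.0 min add J, 100% of the amount charged, then wait 3.0 min
- delta: at 6.0 min raise the temperature by 10 K, then wait 3.0 min
- alpha: change nothing and wait 3.0 min more

- what is taken out of Q is counted as made
- steps that have been proposed: L + J <-> Q + G; Q <-> E; G -> X; J + D -> Z
- the earlier runs do not show what temperature does; that part of a forecast is a guess
- additions bring no volume worth counting

1. Q, in percent of the L first charged, at 6.0 min
2. the remedy with the largest gain of Q, or "none" below 2 percentage points (zeta / eta / delta / alpha / none)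
3. Q present, with what was taken out counted in, in percent of the L first charged, after delta
4. Q present, with what was taken out counted in, in percent of the L first charged, after alpha

The proposed steps are L + J <-> Q + G, Q <-> E, G -> X and J + D -> Z. The first moves L and J one for one in either direction, the last takes J with D, and the other two touch neither L nor J. So you can keep a balance, as for a tank, with no rate constant. Work in fractions of the L charge. Once D is used up, J left minus L left holds one value, which I call the gap. For the ash flask:

gap = J charged − L charged − D charged = 1.05 − 1 − 0.0200 = 0.0300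

The alder run has a gap of 0.0200. The extra D in alder takes J worth 1.00% of the L charge, while a single reading scatters by 1.5 percentage points. So treat D as a small correction and carry the alder readings over to ash unchanged. The ash readings flatten near 38% by 3.00 min, and the alder readings from 4.00 min to 6.00 min average:

Q = 39.7%

That is my reckoning for Q in the ash flask at 6.0 min. The forecast is a little lower, at 39%. It picks zeta, with 41% after delta and 40% after alpha, and says of D: “so it matters little”.

The flask gives 40.2%, and the best remedy is zeta, with a gain of 20 points. Eta gains 7.9 points. Delta gives 45.7% and alpha 41.0%. The step J + D -> Z makes no difference worth counting to Q in this flask.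

    L + J ⇌ Q + G (K = 5.30, k = 0.410 M⁻¹ s⁻¹, Ea = 47.0 kJ mol⁻¹, ΔH = −29.0 kJ mol⁻¹)
    Q ⇌ E (K = 0.970, k = 0.0330 s⁻¹, Ea = 91.0 kJ mol⁻¹, ΔH = −26.0 kJ mol⁻¹)
    G → X (k = 9.90 × 10⁻⁴ s⁻¹, Ea = 90.0 kJ mol⁻¹)
    J + D → Z (k = 180 M⁻¹ s⁻¹, Ea = 45.0 kJ mol⁻¹)
    (constants at 60 °C)

In the ash flask at 6.00 min, D stands at 0%, L at 21.1%, and J at 22.9% of its own charge, which is 0.240 of the L charge. J minus L is 0.0300, the gap again. Now take a neighbouring flask, the same but with 0.260 equiv of J. Its gap is −0.760, and the negative sign marks J as the limiting reagent, so at least 0.760 of the L must remain once D is used up. At 6.00 min that neighbouring flask holds D at 0%, L at 76.6%, J at 2.26% of its own charge, and Q at 11.9%.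

Readings and results come from a simulation with constants of no real substance.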